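**Strategy.** The key step exploits the fact that the cyclopentane ring (C8–C12), the oxygens on C9 and C11 and the oxygen on C15 all sit on one unbranched C20 chain. The C8–C12 bond and these C–O bonds are therefore disconnected back to all-Z icosa-8,11,14-trienoic acid 1. Prostaglandin H synthase adds two molecules of O2 (2) to 1 in one enzyme-bound radical cascade that closes the dioxolane and the cyclopentane and sets C8, C9, C11, C12 and C15, giving hydroperoxy endoperoxide 3. In the same flask 3 is reduced and isomerised to the 9-keto-11-hydroxy compound, and hydrogenation of C13=C14 finishes the synthesis. The precursor is the purchased free acid 1 with its three skipped Z alkenes.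

Key step: step 1

Assumption: acid 1 (all-Z, free of hydroperoxides, kept under argon until use) and ram seminal vesicle microsomes, which carry both PGH synthase-1 and the glutathione-dependent PGE isomerase, are bought; purified ovine PGH synthase-1 combined with recombinant microsomal PGE synthase-1 would serve in the same way.

Numbering: prostanoic acid numbering is used throughout (C1 = carboxyl carbon, ring = C8–C12, α = the ring face that carries the C8 chain).

**Step 1**
Reactants: 1 dihomo-γ-linolenic acid; 2 dioxygen (two molecules)
Product: 5 prostaglandin E1 (PGE1), via prostaglandin G1 3 (not isolated), via prostaglandin H1 4 (not isolated)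
Conditions: ram seminal vesicle microsomes (added in portions), O2 (1 atm), hydroquinone (1.2 equiv), glutathione (2 mM), hematin C34H33FeN4O5 (1 µM), 0.1 M Tris·HCl pH 8.0, 37 °C, 1 added as NH4 salt; then citric acid to pH 3 at 0 °C, EtOAc extraction
Reagents that add atoms: dioxygen (compound 2), O=O
Why: The enzyme-bound tyrosyl radical removes the bis-allylic 13-pro-S hydrogen of 1, the C11–C15 pentadienyl radical binds the first O2 at C11, the two ring closures follow, and the C13–C15 allyl radical binds the second O2 at C15 before the peroxyl radical is quenched to hydroperoxide 3 by the tyrosine O–H; the closest known reaction type is the peroxyl-radical (autoxidative) bicyclisation of skipped polyenes. The 1,2-dioxolane (C9, C10, C11 and both oxygens) closes by 5-exo-trig addition of the C11 peroxyl radical to C9 of the C8=C9 alkene, and the cyclopentane (C8–C12) closes by 5-exo-trig addition of the C8 radical to C12 of the conjugated C12–C15 diene, which together make the 2,3-dioxabicyclo[2.2.1]heptane. C11 is set by O2 arriving on the chain face opposite to the abstracted hydrogen, C9 by the cis bridge that the dioxolane demands, C8 and C12 (trans chains) by the folded chain conformation that the hydrophobic channel enforces against the cis preference of the free radical closure, and C15 (S) by the single face of the allyl radical that the channel leaves open to O2. The step needs abstraction at C13 and not C10, first oxygenation at C11 and not C15, and trans and not cis carbocyclisation; the C1 carboxylate held at the channel entrance (hence the free acid and not an ester) fixes the register of the chain, and the Z alkenes at C8, C11 and C14 provide the weak C13–H bond and the spacing that both 5-exo closures require. In the same flask the heme peroxidase site of the synthase reduces the 15-hydroperoxide of 3 to the alcohol of 4 with hydroquinone as the electron donor, and the glutathione-dependent isomerase removes the C9 hydrogen with O–O cleavage (an enzyme-directed Kornblum–DeLaMare-type opening), so that the C9 ketone and the 11α-hydroxyl of 5 arise without change at C8, C11, C12 or C15.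

**Step 2**
Reactants: 5 prostaglandin E1 (PGE1)
Product: 6 13,14-dihydro-PGE1 (the target)
Conditions: H2 (3 atm), RhCl(PPh3)3 (10 mol %), degassed toluene/EtOH (1:1), 25 °C
Reagents that add atoms: none
Why: Homogeneous catalytic hydrogenation with the monovalent rhodium complex adds H2 to the only C=C bond (E-C13=C14) under neutral conditions, leaving the C9 ketone, the carboxylic acid, the C15–O bond and the elimination-prone β-ketol untouched, so C8, C11, C12 and C15 are carried over unchanged and no new stereocentre arises.

**Compound list**
1 | dihomo-γ-linolenic acid, (8Z,11Z,14Z)-icosa-8,11,14-trienoic acid | CCCCC/C=C\C/C=C\C/C=C\CCCCCCC(=O)O | starting material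
2 | dioxygen | O=O | starting material
3 | prostaglandin G1, 9α,11α-epidioxy-15S-hydroperoxyprost-13E-en-1-oic acid (C8 chain α, C12 chain β) | CCCCC[C@H](OO)/C=C/[C@H]1[C@H]2C[C@H](OO2)[C@@H]1CCCCCCC(=O)O | intermediate
4 | prostaglandin H1, 9α,11α-epidioxy-15S-hydroxyprost-13E-en-1-oic acid | CCCCC[C@H](O)/C=C/[C@H]1[C@H]2C[C@H](OO2)[C@@H]1CCCCCCC(=O)O | intermediate
5 | prostaglandin E1, (8R,11R,12R,13E,15S)-11,15-dihydroxy-9-oxoprost-13-en-1-oic acid | CCCCC[C@H](O)/C=C/[C@H]1[C@H](O)CC(=O)[C@@H]1CCCCCCC(=O)O | intermediate
6 | 13,14-dihydro-PGE1, (8R,11R,12R,15S)-11,15-dihydroxy-9-oxoprostan-1-oic acid, that is 7-[(1R,2R,3R)-3-hydroxy-2-[(3S)-3-hydroxyoctyl]-5-oxocyclopentyl]heptanoic acid | CCCCC[C@H](O)CC[C@H]1[C@H](O)CC(=O)[C@@H]1CCCCCCC(=O)O | target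

Total step count: 2
Longest linear sequence: 2 steps (1 → 5 → 6)

**Steps most likely to fail** (the route has two steps, so both are ranked)

1. Step 1 (key step). The endoperoxide 4 may escape the isomerase and decay without the enzyme, by opening towards the 11-keto-9-hydroxy isomer and by fragmentation with loss of malondialdehyde. The β-ketol of 5 may also lose water during isolation from the incubation, and self-inactivation of the synthase may stop the conversion early. The fallback sets out from 1 and returns at 5; it keeps the oxygenation but no longer isomerises the endoperoxide. Acid 1 is oxygenated with the same microsomes and hydroquinone but without glutathione, so that the isomerase is idle, and 3 and 4 form as before. After a few minutes the mixture is quenched at 0 °C with SnCl2 in EtOH, which reduces the O–O bond of 4 and any remaining 3 to the stable triol acid prostaglandin F1α F1. Me3SiNEt2 in acetone at −45 °C should silylate the acid and the less hindered 11- and 15-hydroxyls, giving PGF1α 11,15-bis(trimethylsilyl) ether trimethylsilyl ester F2. Oxidation of the free 9α-hydroxyl with CrO3·2C5H5N (hexavalent chromium) in CH2Cl2 at 0 °C should give PGE1 11,15-bis(trimethylsilyl) ether trimethylsilyl ester F3. AcOH/H2O/MeOH at 25 °C then removes the three silyl groups and rejoins the route at 5.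

2. Step 2. Hydrogen uptake may be slow at the E-disubstituted alkene flanked by the ring and the carbinol. A rhodium hydride may instead move the double bond and turn the allylic alcohol into the C15 ketone, and long reaction times may cause loss of water from the β-ketol. The fallback sets out from 5 and returns directly at 6. It replaces metal catalysis by transfer of H2 from diimide, generated in the flask from KO2CN=NCO2K and AcOH in MeOH at 0–25 °C. The concerted syn delivery to C13=C14 cannot isomerise the allylic alcohol, cleave the C15–O bond or touch the ketone. No new compound arises on this way (entry F0).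

**Further compounds**
F1 | step 1 | prostaglandin F1α, 9α,11α,15S-trihydroxyprost-13E-en-1-oic acid | CCCCC[C@H](O)/C=C/[C@H]1[C@H](O)C[C@H](O)[C@@H]1CCCCCCC(=O)O
F2 | step 1 | PGF1α 11,15-bis(trimethylsilyl) ether trimethylsilyl ester | CCCCC[C@H](O[Si](C)(C)C)/C=C/[C@H]1[C@H](O[Si](C)(C)C)C[C@H](O)[C@@H]1CCCCCCC(=O)O[Si](C)(C)C
F3 | step 1 | PGE1 11,15-bis(trimethylsilyl) ether trimethylsilyl ester | CCCCC[C@H](O[Si](C)(C)C)/C=C/[C@H]1[C@H](O[Si](C)(C)C)CC(=O)[C@@H]1CCCCCCC(=O)O[Si](C)(C)C
F0 | step 2 | none | none
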